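Two questions stood on this flask, and I answered both from one number: the excess of right-handed substrate at which the flask stopped gaining.

| flask | left-handed substrate | right-handed substrate | coupling partner | protic impurity | catalyst | remark | time |
|---|---|---|---|---|---|---|---|
| ochre | 20 mM | 20 mM | 30 mM | 1 mM | 0.40 mM | run made earlier |  |
| amber | 20 mM | 20 mM | 30 mM | 4 mM | 0.40 mM | run made earlier |  |
| violet | 20 mM | 20 mM | 30 mM | 2 mM | 0.20 mM | run made earlier |  |
| flask | 20 mM | 20 mM | 30.0 mM | 2.00 mM | 0.40 mM |  | 50 h |

1. whether the excess of right-handed substrate over left-handed substrate among what is left of the two reaches 98 % by 50 h (no / yes)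
2. the highest excess of right-handed substrate over left-handed substrate among what is left of the two up to 50 h

- catalyst is single-handed; left-handed substrate and right-handed substrate are mirror images of each other, charged as a racemate, each of them at the stated concentration
- the analysis behind the earlier runs scatters by 0.5 percentage points, standard deviation
- candidate steps: coupling partner + catalyst + left-handed substrate -> catalyst + left-handed product; coupling partner + catalyst + right-handed substrate -> catalyst + right-handed product; left-handed substrate <-> right-handed substrate; catalyst <-> dormant form; coupling partner + protic impurity -> quenched reagent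

- ochre (time / h: right-handed substrate / %, left-handed substrate / %): 5.00: 48.1, 46.6; 10.0: 46.5, 43.6; 15.0: 45.8, 41.8; 30.0: 42.2, 38.8; 60.0: 37.3, 34.0
- amber (time / h: right-handed substrate / %, left-handed substrate / %): 5.00: 48.5, 45.8; 10.0: 47.9, 44.1; 15.0: 46.3, 42.4; 30.0: 42.6, 38.6; 60.0: 37.2, 34.6
- violet (time / h: right-handed substrate / %, left-handed substrate / %): 5.00: 49.1, 47.5; 10.0: 48.4, 45.9; 15.0: 47.5, 45.9; 30.0: 45.4, 43.8; 60.0: 42.0, 39.3

(standard deviation of a reading: 0.5 percentage points)

I followed one left-handed molecule. At each fork it could couple, at a rate a per hour that scales with [catalyst][coupling partner], or invert, at r per hour. Its right-handed twin coupled at b and inverted at r. A small excess therefore stopped growing at (a−b)/(4r), where uneven coupling made it as fast as inversion erased it.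

The first row of the table gave the split. Adding the ochre and amber losses at 5.00 h, left-handed over right-handed, I read a selectivity factor a/b of 2.24.

The rows from 15.0 h to 60.0 h gave the plateau. Ochre read 4.46 % and amber 4.34 %, although their impurity charges were 1 mM and 4 mM. Pooled, they read 4.40 %.

From these two readings came the fork ratio a/r, the couplings of a left-handed molecule per inversion, 0.319. That is a chance of 24.2 % of coupling at a fork.

Violet had half the catalyst, so the ratio should halve and the plateau fall to 2.20 %. Violet's same rows read 2.24 %.

The flask had ochre's catalyst and an impurity charge of 2.00 mM, between the two runs, so I committed to a top near 4.40 % and to no for 98 %.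

The forecast, holding that “the substrates must be racemising and holding it at a plateau”, gave no and a top of 4.8 %.

The flask gave no and a top of 4.60 %. At 14.7 h its left-handed substrate was used by coupling at 0.39 of the rate of its forward inversion, less than by inversion. My fork ratio of 0.319, read from the rows of the earlier runs, was lower than this value of the flask at that one moment.

    coupling partner + catalyst + left-handed substrate → catalyst + left-handed product (k = 31.0 L² mol⁻² min⁻¹)
    coupling partner + catalyst + right-handed substrate → catalyst + right-handed product (k = 12.0 L² mol⁻² min⁻¹)
    left-handed substrate ⇌ right-handed substrate (k = 3.80 × 10⁻⁴ min⁻¹)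
    catalyst ⇌ dormant form (K = 1.40, k = 0.00110 min⁻¹)
    coupling partner + protic impurity → quenched reagent (k = 0.160 L mol⁻¹ min⁻¹)

With 1.0 mM of catalyst and [coupling partner] taken as in this flask, the fork ratio becomes 0.797 and the plateau 11.0 %. The computed top of that flask is 9.40 %, lower than this reckoning.

Readings and results were generated by integration with constants of no real substance; scatter was added.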